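## Structural features

Compound 20 is an oxolane (ring atoms O1, C2, C3, C4, C5) in which the two carbons next to oxygen, C2 and C5, are plain CH2 groups. C4 carries a 4-hydroxy-3-methoxybenzyl group through the benzylic carbon, called C7′ here. C3 carries the secondary carbinol carbon, called C7, which bears the second 4-hydroxy-3-methoxyphenyl ring. C7, C3 and C4 are contiguous stereocentres, all R, and the two ring substituents are trans. The fragile part is the benzylic alcohol para to a free phenol: acid ionises it towards a quinone methide and hydrogenation can cut its C–O bond, so the carbinol should appear late and the phenols stay masked to the end. The real difficulty is stereochemical: C4 has no neighbouring functional group to control it, C3 can be adjusted only while C7 is a carbonyl carbon, and C7 is an acyclic centre next to a branched carbon. The key step exploits the fact that C3 and C4 are adjacent ring carbons, each holding one exocyclic carbon, C7 at ketone level and C7′ as CH2. A bond drawn between C7 and C7′ gives a cyclobutane fused to the oxolane, the [2+2] adduct of an aryl enone equivalent with the alkene of 2,5-dihydrofuran; breaking that bond again by retro-aldol leaves a 1,5-keto ester.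

## Logic of the disconnections

**20 ⇒ 19.** The two phenolic O–CH2Ph bonds are cut. Benzyl ethers are transparent above 300 nm and indifferent to methoxide, hydroxide, arylzinc and borane, so one protecting group serves both arenes from first step to last. The gain is that no free phenol passes through base or metal chemistry. The demand is a hydrogenolysis that removes O-benzyl without cutting the benzylic C7–O bond.

**19 ⇒ 18.** The C7–H bond is cut and C7 returns to a carbonyl carbon. The ketone is what the fragmentation delivers and what makes C3 adjustable, so the carbinol is made last but one. One stereocentre disappears. The forward step must deliver hydride to one face of an aryl ketone with a stereocentre next to it, under reagent control.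

**18 ⇒ 13 + 17 (17 from 15, 15 from 14).** The C7′–aryl bond is cut. C7′ is left by the photochemical sequence as the α-carbon of a carboxylic acid, so exchanging the carboxyl carbon for an arene is the shortest way to the benzyl group. The molecule splits into a ring fragment and a simple aryl metal. The forward step needs the primary radical from 13 to be captured by nickel faster than it is reduced or dimerised, and a nucleophile mild enough to spare the ketone and its α-hydrogen, hence zinc.

**13 ⇒ 12 ⇒ 11.** Only acyl C–O bonds change (active ester, acid, methyl ester). Nothing is simplified in the skeleton; the demand is merely that C3, already at equilibrium, is not disturbed.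

**11 ⇒ 8 (through 10 and 9).** Backwards, C3 returns to cis, the C7–C7′ bond is re-formed in the aldol sense, and hydroxyl and ester are tied up as the acylal of 5. An open 1,5-keto ester becomes a rigid tricycle in which the C3/C4 relationship is dictated by ring fusion and the absolute configuration is tied to an auxiliary. Forward, one basic medium must open the acylal, trigger retro-aldol cleavage and equilibrate C3 to trans without β-eliminating O1 from the ketone enolate. Doing all three in one operation saves two steps.

**8 ⇒ 6 + 7.** The bonds C3–C7 and C4–C7′ are cut, undoing the cyclobutane as a [2+2] cycloaddition. Two skeletal bonds, one ring and four stereocentres vanish; what remains is a symmetric achiral alkene and a flat enone acetal.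
- A check of the descriptors shows that the spiro carbon has the same configuration in 6 and 8, that C4 of 8 is that of 20, and that C3 of 8 is its epimer. The structures are consistent and need no correction.
- Face selectivity alone does not fix C4. The syn adduct formed on the same face has mirror-image oxolane carbons, so the anti orientation is equally required.
- 8 must therefore be purified to one diastereomer before the auxiliary is removed.

**6 ⇒ 4 + 5.** The two acetal C–O bonds at the spiro carbon are cut. This separates the chiral auxiliary from an achiral β-keto ester. 6 is specified as the (R)-spiro epimer and keeps the benzyl ether. The forward condensation forms both spiro epimers, so they must be separable, and the acid must not epimerise 5 at its isopropyl-bearing carbon.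

**4 ⇒ 2 + 3, and 2 ⇒ 1.** The C7–C7′ bond is cut again, now as a Claisen disconnection, and then the O–benzyl bond. Because 2 cannot enolise, the condensation with the enolate of 3 is unambiguous. For that reason an ester is preferred to a methyl ketone enolate with a carbonate-type acylating agent, where O-acylation competes. All four starting materials (1, 3, 5, 14) and 7 are bulk chemicals.

## Other disconnections considered

**Alternative 1:** The cut is the ring bond C3–C4.
- Forward: the vinylic bromide of the epoxy ether A1 is exchanged with t-BuLi, and the alkenyllithium opens the (2S,3S)-epoxide at its non-benzylic carbon in a 5-exo-tet substitution with inversion. This closes the oxolane, sets C3 and frees the C7 hydroxyl, giving the benzylidene carbinol A2.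
- In favour: C3 and C7 both descend from one Sharpless epoxidation of predictable sense, the substitution is stereospecific, and A2 already holds both arenes and every carbon of 20.
- Against: A1 is an electron-rich aryl epoxide that would rearrange or open with traces of acid, and it must tolerate an alkyllithium. Attack at the activated benzylic epoxide carbon (6-endo) would compete. C4 must then be created by hydrogenating the exocyclic alkene of A2 with hydrogen delivered cis to the C3 substituent, which would need a hydroxyl-directed catalyst such as [Ir(cod)(PCy3)(py)]PF6; on Pd/C the open face and the benzylic C–O bond would both be at risk.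
- Comparison: on structure the alternative is the better at C7 (no late reduction under double stereodifferentiation) and the equal at C3. The chosen plan is the better at C4, which it fixes on a rigid bicycle. On mechanism, a polar SN2 opening is easier to predict than the face choice of an excited state, a point for the alternative. On step economy A2 would stand about two steps from 20 against seven from 8, so the alternative is the equal or slightly the better overall, at the price of a more fragile precursor.

**Alternative 2:** The cut is C2–C3.
- Forward: Me3SiOTf ionises the O–CH2–O unit of the dihydrodioxepine A3 at the enol-ether oxygen, and the enolate carbon adds to the oxocarbenium carbon. The seven-membered ring contracts to the oxolane aldehyde A4.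
- In favour: the trans C3/C4 relationship should come out of the key step itself, the aldehyde is ready to accept the second arene as an aryl metal, and neither photochemistry nor decarboxylative coupling is needed.
- Against: the stereocentre of A3, which becomes C4, must be made beforehand in enantiopure form, a task as large as the one the auxiliary solves here. A formaldehyde acetal ionises reluctantly and must break at the right oxygen. A4 is an epimerisable aldehyde, and aryl-metal addition would set C7 under substrate control only, so oxidation to 18 and a controlled reduction would probably still be needed.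
- Comparison: the alternative is the better on the C3/C4 relative configuration (no separate equilibration) and the equal in the end game from 18. It is weaker on absolute stereocontrol, which the rearrangement only transmits. The step count would be comparable once A3 is included.

**Alternative 3:** The cut is threefold: O1–C2, C3–C4 and C7′–aryl.
- Forward: a sodium propargylic alkoxide adds to diethyl methylenemalonate A5. The malonate enolate then attacks the alkyne activated by an arylpalladium iodide, formed from PdCl2(PPh3)2 after reduction to zerovalent palladium and oxidative addition. Anti-carbopalladation and reductive elimination would give the benzylidene diester A6.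
- In favour: three bonds and the ring in one operation from three achiral pieces, and no photochemical equipment. In bonds formed per step it is the better (three against two).
- Against: A6 has no stereocentre. C4 would arise from hydrogenating a trisubstituted alkene with no directing group, one ester must be removed and the other turned into the aryl ketone, and C3 still needs equilibration. A5 polymerises readily.
- Comparison: for racemic material the alternative would be the shorter and the better. For a single enantiomer it lacks any source of absolute configuration, and its end game from A6 is no shorter than the one from 8. It is the equal of the chosen plan in needing a late C7 reduction.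

Key step: step 4

Assumption: the excited (6R)-spiro acetal 6 is taken to react on the face of its C5=C6 bond remote from the isopropyl-bearing carbon of the menthane ring, the face that leads to 8; if the other face reacts, the (6S) epimer from the same condensation takes its place and nothing else changes.

## Route

Step 1
Reactants: 1 methyl 4-hydroxy-3-methoxybenzoate (methyl vanillate)
Product: 2 methyl 4-(benzyloxy)-3-methoxybenzoate
Conditions: BnBr (1.1 equiv), K2CO3 (1.5 equiv), DMF, 60 °C
Reagents that add atoms: benzyl bromide, BrCc1ccccc1
Why: Williamson ether synthesis: the phenoxide displaces bromide from benzyl bromide by SN2; the methyl ester is inert and no stereocentre is involved.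

Step 2
Reactants: 2 methyl 4-(benzyloxy)-3-methoxybenzoate; 3 tert-butyl acetate
Product: 4 tert-butyl 3-[4-(benzyloxy)-3-methoxyphenyl]-3-oxopropanoate
Conditions: 3 (2.4 equiv), LiN(SiMe3)2 (2.5 equiv), THF, −78 → −20 °C; then cold 1 M HCl
Reagents that add atoms: none
Why: Crossed Claisen condensation: only 3 can form an enolate, and deprotonation of the β-keto ester product by the excess base makes the acylation irreversible. The tert-butyl ester is chosen because step 3 needs an ester that leaves as isobutene under acid.

Step 3
Reactants: 4 tert-butyl 3-[4-(benzyloxy)-3-methoxyphenyl]-3-oxopropanoate; 5 (−)-menthone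
Product: 6 (6R,7S,10R)-4-[4-(benzyloxy)-3-methoxyphenyl]-7-isopropyl-10-methyl-1,5-dioxaspiro[5.5]undec-3-en-2-one
Conditions: 5 (1.5 equiv), Ac2O (3 equiv), conc. H2SO4 (0.2 equiv), 0 °C → rt; chromatography and crystallisation to remove the spiro epimer
Reagents that add atoms: none
Why: Acid-catalysed condensation of a β-keto ester with a ketone to a 1,3-dioxin-4-one: H2SO4 removes the tert-butyl group as isobutene, and the enol and carboxyl oxygens close the acetal on the carbonyl carbon of 5 while Ac2O takes up the water. The spiro carbon is the only new stereocentre and forms as both epimers, which are diastereomers and are separated; low temperature and short acid contact limit epimerisation of 5.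

Step 4
Reactants: 6 (6R,7S,10R)-4-[4-(benzyloxy)-3-methoxyphenyl]-7-isopropyl-10-methyl-1,5-dioxaspiro[5.5]undec-3-en-2-one; 7 2,5-dihydrofuran
Product: 8 cis-anti-cis photoadduct: 3-oxabicyclo[3.2.0]heptane whose C7 (S) carries the 4-benzyloxy-3-methoxyphenyl group and the acetal oxygen and whose C6 (R) carries the lactone carbonyl, C6 and C7 being bridged by the C(=O)–O–C(spiro, R)–O chain of the menthone acetal; ring-fusion carbons C1 (S) and C5 (S); oxolane on the cyclobutane face opposite to the dioxanone
Conditions: hν (λ ≥ 300 nm, Pyrex), 7 (15 equiv), EtOAc, −40 °C, degassed; chromatography to a single diastereomer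
Reagents that add atoms: none
Why: Light above 300 nm excites the aryl-conjugated enone chromophore of 6, and the triplet reached by intersystem crossing bonds to one alkene carbon of 7 to give a triplet 1,4-diradical that closes after spin inversion; this is the enone–alkene [2+2] photocycloaddition of 1,3-dioxin-4-ones with cyclic alkenes, the first half of a de Mayo sequence. The cyclobutane is the only ring closed, in a stepwise two-bond mode (intermolecular radical addition, then radical–radical recombination), and its two new bonds are C3–C7 and C4–C7′. C3 and C4 come out cis, and so do C7 and C7′, because a trans-fused four-membered ring on the oxolane or on the dioxanone would be too strained for the diradical to close. The face of the C5=C6 bond is selected by the menthane ring of the spiro acetal, which is taken to leave open the side away from its isopropyl-bearing carbon, and this fixes C7 and C7′. The oxolane then lies on the cyclobutane face opposite to the dioxanone oxygen and carbonyl (anti, the less crowded approach), and face plus anti orientation together give C4 the configuration it has in 20. Because 7 is symmetric no regiochemistry arises; the selectivity needed is facial and anti, served by low temperature and, against dioxinone dimerisation, by the excess of 7. Of the four new stereocentres only C4 persists, so diastereomeric adducts are removed here, before cleavage of the auxiliary would turn them into the enantiomer.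

Step 5
Reactants: 8 cis-anti-cis photoadduct
Product: 11 methyl 2-[(3R,4R)-4-(4-benzyloxy-3-methoxybenzoyl)tetrahydrofuran-3-yl]acetate, via cyclobutanol hydroxy ester 9 (not isolated), via cis keto ester 10 (not isolated)
Conditions: NaOMe (0.3 equiv), MeOH/THF, 0 °C → rt
Reagents that add atoms: methanol, CO
Why: Methoxide opens the acylal carbonyl, the hemiketal alkoxide sheds menthone, and the tertiary cyclobutanolate of 9 undergoes retro-aldol cleavage of the C7–C7′ bond (strain release, ester enolate as leaving group), the fragmentation half of the de Mayo sequence. The cis keto ester 10 has its only acidic ring hydrogen at C3, α to the aryl ketone, and the same base equilibrates it to the more stable trans isomer 11, while C4 is not acidic and keeps the configuration set in step 4. Sub-stoichiometric methoxide at room temperature is used because the ketone enolate has O1 in the β position; elimination is held back by the poor overlap of the ring C2–O1 bond with the exocyclic enolate.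

Step 6
Reactants: 11 methyl 2-[(3R,4R)-4-(4-benzyloxy-3-methoxybenzoyl)tetrahydrofuran-3-yl]acetate
Product: 12 2-[(3R,4R)-4-(4-benzyloxy-3-methoxybenzoyl)tetrahydrofuran-3-yl]acetic acid
Conditions: LiOH·H2O (2 equiv), THF/H2O, 0 °C → rt; then 1 M HCl to pH 3
Reagents that add atoms: lithium hydroxide, [Li+].[OH-]
Why: Saponification of a methyl ester by acyl–oxygen cleavage; C3 already sits at its thermodynamic trans position, so enolisation of the ketone costs nothing, and the benzyl ether and oxolane are stable.

Step 7
Reactants: 12 2-[(3R,4R)-4-(4-benzyloxy-3-methoxybenzoyl)tetrahydrofuran-3-yl]acetic acid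
Product: 13 1,3-dioxoisoindolin-2-yl 2-[(3R,4R)-4-(4-benzyloxy-3-methoxybenzoyl)tetrahydrofuran-3-yl]acetate
Conditions: N-hydroxyphthalimide (1.1 equiv), N,N′-diisopropylcarbodiimide (1.1 equiv), DMAP (0.1 equiv), CH2Cl2, rt
Reagents that add atoms: N-hydroxyphthalimide, O=C1c2ccccc2C(=O)N1O
Why: Carbodiimide (Steglich-type) esterification to the N-acyloxyphthalimide, a redox-active ester that accepts one electron and then loses CO2. N-Hydroxyphthalimide traps the O-acylisourea faster than the ketone enol could, since enol-lactone formation would need a tetrasubstituted enol in a fused bicycle.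

Step 8
Reactants: 14 4-bromo-2-methoxyphenol
Product: 15 1-(benzyloxy)-4-bromo-2-methoxybenzene
Conditions: BnBr (1.1 equiv), K2CO3 (1.5 equiv), DMF, 60 °C
Reagents that add atoms: benzyl bromide, BrCc1ccccc1
Why: Williamson ether synthesis as in step 1; the aryl bromide is inert to carbonate.

Step 9
Reactants: 13 1,3-dioxoisoindolin-2-yl 2-[(3R,4R)-4-(4-benzyloxy-3-methoxybenzoyl)tetrahydrofuran-3-yl]acetate; 15 1-(benzyloxy)-4-bromo-2-methoxybenzene
Product: 18 [(3R,4R)-4-(4-benzyloxy-3-methoxybenzyl)tetrahydrofuran-3-yl](4-benzyloxy-3-methoxyphenyl)methanone, via arylmagnesium bromide 16 (not isolated), via arylzinc chloride 17 (not isolated)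
Conditions: 15 (3 equiv), Mg, LiCl, THF, rt; ZnCl2 (1.1 equiv per 15), 0 °C → rt; then 13, NiCl2·glyme (20 mol %), 4,4′-di-tert-butyl-2,2′-bipyridine (40 mol %), THF/DMF, rt
Reagents that add atoms: none
Why: Magnesium insertion and transmetalation give an arylzinc that neither adds to the ketone nor deprotonates C3; under nickel catalysis an arylnickel species transfers one electron to the phthalimide ester, which fragments to CO2, phthalimide anion and the primary C7′ radical, and radical capture at nickel followed by reductive elimination forms the C7′–aryl bond (decarboxylative Negishi-type arylation of a redox-active ester). No stereocentre is made or broken: C4 is β to the radical carbon and C3 stays at its trans equilibrium.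

Step 10
Reactants: 18 [(3R,4R)-4-(4-benzyloxy-3-methoxybenzyl)tetrahydrofuran-3-yl](4-benzyloxy-3-methoxyphenyl)methanone
Product: 19 (R)-[(3R,4R)-4-(4-benzyloxy-3-methoxybenzyl)tetrahydrofuran-3-yl](4-benzyloxy-3-methoxyphenyl)methanol
Conditions: 2-methyl-CBS-oxazaborolidine (1.0 equiv, enantiomer giving the (R)-carbinol), BH3·SMe2 (1.2 equiv), THF, −30 °C; then MeOH, aqueous work-up
Reagents that add atoms: none
Why: Corey–Bakshi–Shibata reduction: the ketone binds to the oxazaborolidine boron with the aryl group in the large-substituent position and the coordinated borane delivers hydride to one face, which with the chosen catalyst enantiomer gives the (R)-carbinol (priority order O > aryl > C3, as for acetophenone). C7 is thus set by the catalyst; a Felkin–Anh analysis with C4 as the large substituent puts the substrate's own bias on the other face, so the pairing is probably mismatched and a full equivalent of catalyst at low temperature is proposed.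

Step 11
Reactants: 19 (R)-[(3R,4R)-4-(4-benzyloxy-3-methoxybenzyl)tetrahydrofuran-3-yl](4-benzyloxy-3-methoxyphenyl)methanol
Product: 20 4-{[(3R,4R)-4-[(R)-hydroxy(4-hydroxy-3-methoxyphenyl)methyl]tetrahydrofuran-3-yl]methyl}-2-methoxyphenol
Conditions: H2 (1 atm), 10% Pd/C, EtOAc, rt, stopped at complete O-debenzylation
Reagents that add atoms: none
Why: Hydrogenolysis of two benzyl aryl ethers on Pd/C; in neutral ethyl acetate at 1 atm the O–benzyl bonds should cleave much faster than the secondary benzylic C7–OH bond. No stereocentre is affected.

## Compound list

1 | methyl 4-hydroxy-3-methoxybenzoate (methyl vanillate) | COC(=O)c1ccc(O)c(OC)c1 | starting material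
2 | methyl 4-(benzyloxy)-3-methoxybenzoate | COC(=O)c1ccc(OCc2ccccc2)c(OC)c1 | intermediate
3 | tert-butyl acetate | CC(=O)OC(C)(C)C | starting material
4 | tert-butyl 3-[4-(benzyloxy)-3-methoxyphenyl]-3-oxopropanoate | COc1cc(C(=O)CC(=O)OC(C)(C)C)ccc1OCc1ccccc1 | intermediate
5 | (−)-menthone, (2S,5R)-2-isopropyl-5-methylcyclohexanone | C[C@@H]1CC[C@H](C(=O)C1)C(C)C | starting material
6 | (6R,7S,10R)-4-[4-(benzyloxy)-3-methoxyphenyl]-7-isopropyl-10-methyl-1,5-dioxaspiro[5.5]undec-3-en-2-one (6-aryl-1,3-dioxin-4-one, spiro acetal of menthone) | COc1cc(C2=CC(=O)O[C@@]3(C[C@H](C)CC[C@H]3C(C)C)O2)ccc1OCc1ccccc1 | intermediate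
7 | 2,5-dihydrofuran | C1C=CCO1 | starting material
8 | cis-anti-cis photoadduct (oxolane, cyclobutane and spiro dioxanone rings; spiro carbon R, aryl-bearing carbon S, ester α-carbon R, both oxolane fusion carbons S) | COc1cc([C@@]23O[C@]4(C[C@H](C)CC[C@H]4C(C)C)OC(=O)[C@@H]2[C@H]2COC[C@@H]32)ccc1OCc1ccccc1 | intermediate
9 | methyl (1S,5S,6R,7S)-7-[4-(benzyloxy)-3-methoxyphenyl]-7-hydroxy-3-oxabicyclo[3.2.0]heptane-6-carboxylate (formed and consumed in step 5) | COc1cc([C@@]2(O)[C@H](C(=O)OC)[C@H]3COC[C@H]32)ccc1OCc1ccccc1 | intermediate
10 | methyl 2-[(3R,4S)-4-(4-benzyloxy-3-methoxybenzoyl)tetrahydrofuran-3-yl]acetate, cis (formed and consumed in step 5) | COC(=O)C[C@H]1COC[C@H]1C(=O)c1ccc(OCc2ccccc2)c(OC)c1 | intermediate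
11 | methyl 2-[(3R,4R)-4-(4-benzyloxy-3-methoxybenzoyl)tetrahydrofuran-3-yl]acetate, trans | COC(=O)C[C@H]1COC[C@@H]1C(=O)c1ccc(OCc2ccccc2)c(OC)c1 | intermediate
12 | 2-[(3R,4R)-4-(4-benzyloxy-3-methoxybenzoyl)tetrahydrofuran-3-yl]acetic acid | OC(=O)C[C@H]1COC[C@@H]1C(=O)c1ccc(OCc2ccccc2)c(OC)c1 | intermediate
13 | 1,3-dioxoisoindolin-2-yl 2-[(3R,4R)-4-(4-benzyloxy-3-methoxybenzoyl)tetrahydrofuran-3-yl]acetate | O=C(C[C@H]1COC[C@@H]1C(=O)c1ccc(OCc2ccccc2)c(OC)c1)ON1C(=O)c2ccccc2C1=O | intermediate
14 | 4-bromo-2-methoxyphenol | COc1cc(Br)ccc1O | starting material
15 | 1-(benzyloxy)-4-bromo-2-methoxybenzene | COc1cc(Br)ccc1OCc1ccccc1 | intermediate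
16 | [4-(benzyloxy)-3-methoxyphenyl]magnesium bromide (formed and consumed in step 9) | COc1cc([Mg]Br)ccc1OCc1ccccc1 | intermediate
17 | [4-(benzyloxy)-3-methoxyphenyl]zinc chloride (formed and consumed in step 9) | COc1cc([Zn]Cl)ccc1OCc1ccccc1 | intermediate
18 | [(3R,4R)-4-(4-benzyloxy-3-methoxybenzyl)tetrahydrofuran-3-yl](4-benzyloxy-3-methoxyphenyl)methanone | COc1cc(C[C@H]2COC[C@@H]2C(=O)c2ccc(OCc3ccccc3)c(OC)c2)ccc1OCc1ccccc1 | intermediate
19 | (R)-[(3R,4R)-4-(4-benzyloxy-3-methoxybenzyl)tetrahydrofuran-3-yl](4-benzyloxy-3-methoxyphenyl)methanol | COc1cc(C[C@H]2COC[C@@H]2[C@@H](O)c2ccc(OCc3ccccc3)c(OC)c2)ccc1OCc1ccccc1 | intermediate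
20 | 4-{[(3R,4R)-4-[(R)-hydroxy(4-hydroxy-3-methoxyphenyl)methyl]tetrahydrofuran-3-yl]methyl}-2-methoxyphenol | COc1cc(C[C@H]2COC[C@@H]2[C@@H](O)c2ccc(O)c(OC)c2)ccc1O | target

## Step count and least certain steps

Total: 11 steps. Longest linear sequence: 10 steps (steps 1 to 7, then 9 to 11; step 8 is the side branch). If 2 and 15 are purchased, steps 1 and 8 fall away.

**The key step, step 4, is the least certain.** The most likely failure is poor or reversed facial selectivity of the excited dioxinone, because a spiro acetal several atoms from the reacting bond discriminates the two faces only weakly and the preferred face is assumed, not known. Incomplete anti selectivity has the same effect on C4. A second concern is sluggish cycloaddition of a push-pull aryl chromophore, which would give time for dimerisation or for hydrogen abstraction from the allylic ether positions of 7. Two safeguards are built in: 8 is purified as one diastereomer, and step 10 turns any residual enantiomer of 18 into a separable diastereomer of 19. The fallback changes the controlling precursor. It sets out from 4: step 3 also forms the spiro epimer (6S,7S,10R)-4-[4-(benzyloxy)-3-methoxyphenyl]-7-isopropyl-10-methyl-1,5-dioxaspiro[5.5]undec-3-en-2-one F1, which presents the opposite face to the menthane ring. Its irradiation with 7 should give the spiro-epimeric photoadduct F2, with the same four cyclobutane centres as 8. Methoxide treatment as in step 5 takes F2 to 9 and on to 11, where the route is rejoined.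

**Step 9.** The most likely failure is escape of the primary C7′ radical from nickel, leading to reduction or dimerisation, since primary radicals are captured less efficiently than secondary ones. The fallback sets out from 13 and returns at 18. It replaces the organozinc by a reductive cross-electrophile coupling of 13 with the aryl iodide 1-(benzyloxy)-4-iodo-2-methoxybenzene F3, the iodo analogue of 15, using NiBr2·glyme, 4,4′-di-tert-butyl-2,2′-bipyridine and Zn dust in N,N-dimethylacetamide. No aryl metal is preformed, and the radical is generated at the rate at which arylnickel is available.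

**Step 10.** The most likely failure is low diastereoselectivity at C7 from a mismatched pairing of catalyst and substrate, made worse by the small size difference between an aryl group and an α-branched alkyl group. The fallback sets out from 18 and returns at 19. It uses the substrate bias instead of fighting it: LiBH(s-Bu)3 in THF at −78 °C should give mainly the Felkin–Anh epimer (S)-[(3R,4R)-4-(4-benzyloxy-3-methoxybenzyl)tetrahydrofuran-3-yl](4-benzyloxy-3-methoxyphenyl)methanol F4. Mitsunobu esterification (4-nitrobenzoic acid, PPh3, diisopropyl azodicarboxylate, THF, 0 °C) inverts C7 to the (R)-4-nitrobenzoate F5, and K2CO3 in MeOH releases 19.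

**Step 5.** The most likely failure is incomplete cis-to-trans equilibration at C3, or opening of the oxolane by β-elimination of O1 if the base is pushed, because the trans preference of a keto ester with two small substituents may be modest. The fallback sets out from 8 and returns at 18. The cleavage is stopped at 10 (K2CO3, MeOH, 0 °C, short contact), and the cis series is carried forward without equilibration:
- saponification as in step 6 gives the cis acid 2-[(3R,4S)-4-(4-benzyloxy-3-methoxybenzoyl)tetrahydrofuran-3-yl]acetic acid F6;
- esterification as in step 7 gives its N-acyloxyphthalimide F7;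
- arylation as in step 9 gives the cis ketone [(3S,4R)-4-(4-benzyloxy-3-methoxybenzyl)tetrahydrofuran-3-yl](4-benzyloxy-3-methoxyphenyl)methanone F8;
- F8 is equilibrated with DBU in toluene to 18.

At that stage the larger benzyl group should favour trans more strongly and no ester enolate is present.

**Step 11.** The most likely failure is over-reduction, the loss of the C7 hydroxyl by benzylic hydrogenolysis, because the carbinol is para to an oxygen-substituted ring. The fallback sets out from 18 and returns at 20. The benzyl ethers are removed first, at the ketone stage where no benzylic alcohol exists (H2, Pd/C, EtOAc), giving (4-hydroxy-3-methoxyphenyl)[(3R,4R)-4-(4-hydroxy-3-methoxybenzyl)tetrahydrofuran-3-yl]methanone F9. F9 is then reduced as in step 10 with extra BH3·SMe2 (the phenols are held as aryl borates and released on methanolic work-up), directly to 20.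

**Step 3.** The most likely failure is acid damage (partial epimerisation of 5, cleavage of the benzyl ether) or an unfavourable spiro ratio. The fallback sets out from 4 and returns at 6 under neutral conditions. 4 is heated with 5 in refluxing toluene with removal of tert-butanol. Thermal loss of the alcohol gives the aroylketene 3-[4-(benzyloxy)-3-methoxyphenyl]-3-oxoprop-1-en-1-one F10, which adds to the carbonyl group of 5 in a [4+2] cycloaddition to give 6 together with its spiro epimer.

Further compounds
F1 | step 4 | (6S,7S,10R)-4-[4-(benzyloxy)-3-methoxyphenyl]-7-isopropyl-10-methyl-1,5-dioxaspiro[5.5]undec-3-en-2-one (spiro epimer of 6) | COc1cc(C2=CC(=O)O[C@]3(C[C@H](C)CC[C@H]3C(C)C)O2)ccc1OCc1ccccc1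
F2 | step 4 | spiro-epimeric photoadduct (cyclobutane centres as in 8, spiro carbon S) | COc1cc([C@@]23O[C@@]4(C[C@H](C)CC[C@H]4C(C)C)OC(=O)[C@@H]2[C@H]2COC[C@@H]32)ccc1OCc1ccccc1
F3 | step 9 | 1-(benzyloxy)-4-iodo-2-methoxybenzene | COc1cc(I)ccc1OCc1ccccc1
F4 | step 10 | (S)-[(3R,4R)-4-(4-benzyloxy-3-methoxybenzyl)tetrahydrofuran-3-yl](4-benzyloxy-3-methoxyphenyl)methanol | COc1cc(C[C@H]2COC[C@@H]2[C@H](O)c2ccc(OCc3ccccc3)c(OC)c2)ccc1OCc1ccccc1
F5 | step 10 | (R)-[(3R,4R)-4-(4-benzyloxy-3-methoxybenzyl)tetrahydrofuran-3-yl](4-benzyloxy-3-methoxyphenyl)methyl 4-nitrobenzoate | COc1cc(C[C@H]2COC[C@@H]2[C@@H](OC(=O)c2ccc(cc2)[N+](=O)[O-])c2ccc(OCc3ccccc3)c(OC)c2)ccc1OCc1ccccc1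
F6 | step 5 | 2-[(3R,4S)-4-(4-benzyloxy-3-methoxybenzoyl)tetrahydrofuran-3-yl]acetic acid (cis) | OC(=O)C[C@H]1COC[C@H]1C(=O)c1ccc(OCc2ccccc2)c(OC)c1
F7 | step 5 | 1,3-dioxoisoindolin-2-yl 2-[(3R,4S)-4-(4-benzyloxy-3-methoxybenzoyl)tetrahydrofuran-3-yl]acetate (cis) | O=C(C[C@H]1COC[C@H]1C(=O)c1ccc(OCc2ccccc2)c(OC)c1)ON1C(=O)c2ccccc2C1=O
F8 | step 5 | [(3S,4R)-4-(4-benzyloxy-3-methoxybenzyl)tetrahydrofuran-3-yl](4-benzyloxy-3-methoxyphenyl)methanone (cis) | COc1cc(C[C@H]2COC[C@H]2C(=O)c2ccc(OCc3ccccc3)c(OC)c2)ccc1OCc1ccccc1
F9 | step 11 | (4-hydroxy-3-methoxyphenyl)[(3R,4R)-4-(4-hydroxy-3-methoxybenzyl)tetrahydrofuran-3-yl]methanone | COc1cc(C[C@H]2COC[C@@H]2C(=O)c2ccc(O)c(OC)c2)ccc1O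
F10 | step 3 | 3-[4-(benzyloxy)-3-methoxyphenyl]-3-oxoprop-1-en-1-one (aroylketene) | COc1cc(C(=O)C=C=O)ccc1OCc1ccccc1
A1 | alternative 1 | (2S,3S)-2-({[(2Z)-3-(4-benzyloxy-3-methoxyphenyl)-2-bromoprop-2-en-1-yl]oxy}methyl)-3-(4-benzyloxy-3-methoxyphenyl)oxirane | COc1cc(/C=C(\Br)COC[C@@H]2O[C@H]2c2ccc(OCc3ccccc3)c(OC)c2)ccc1OCc1ccccc1
A2 | alternative 1 | (R)-[(3R,4E)-4-(4-benzyloxy-3-methoxybenzylidene)tetrahydrofuran-3-yl](4-benzyloxy-3-methoxyphenyl)methanol | COc1cc(/C=C2/COC[C@@H]2[C@@H](O)c2ccc(OCc3ccccc3)c(OC)c2)ccc1OCc1ccccc1
A3 | alternative 2 | (5R)-5-(4-benzyloxy-3-methoxybenzyl)-4,5-dihydro-1,3-dioxepine | COc1cc(C[C@H]2COCOC=C2)ccc1OCc1ccccc1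
A4 | alternative 2 | (3R,4R)-4-(4-benzyloxy-3-methoxybenzyl)tetrahydrofuran-3-carbaldehyde | COc1cc(C[C@H]2COC[C@@H]2C=O)ccc1OCc1ccccc1
A5 | alternative 3 | diethyl methylenemalonate | C=C(C(=O)OCC)C(=O)OCC
A6 | alternative 3 | diethyl (Z)-4-(4-benzyloxy-3-methoxybenzylidene)dihydrofuran-3,3(2H)-dicarboxylate | COc1cc(/C=C2\COCC2(C(=O)OCC)C(=O)OCC)ccc1OCc1ccccc1
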